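## Analysis of the target

The target, (2R,5S)-5-bromo-2-[(1R,3S,4S)-4-bromo-3-chloro-4-methylcyclohexyl]-2,6,6-trimethyloxane, is a C15 bisabolane. An oxane (ring A: O1, C2–C6) and a cyclohexane (ring B: C1'–C6') are joined by one single bond, C2–C1', between a fully substituted ether carbon and a ring methine.

Ring A carries an equatorial secondary bromide at C5, next to the gem-dimethyl carbon C6. It is trans to ring B on C2 (both equatorial), so the C2 methyl group is axial.

Ring B carries an axial tertiary bromide at C4' (methyl equatorial) and an axial secondary chloride at C3'. The two halogens are trans-diaxial; chlorine is trans and bromine cis to the equatorial C1' substituent.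

C2 and C1' are the awkward pair among the five stereocentres. They are adjacent, yet C1' is stereogenic only because C3'/C4' differ from C5'/C6'. Its two ring arms are identical for three bonds, so ordinary 1,2-induction between C1' and C2 cannot be relied on.

The halogen pattern is the second problem. Tertiary bromide next to secondary chloride is the reverse of what electrophilic Br–Cl addition to a C3'=C4' alkene gives (chloride on the tertiary carbon).

The sensitive groups are the tertiary bromide (ionisation, elimination), the vicinal dihalide, the β-bromo ether at C5/C6 and the di-tertiary ether O1, which can ionise at C2 under strong acid.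

The route is built on two features. The first is the hindered C2–C1' bond. The second is the latent mirror symmetry of ring B about the C1'···C4' axis: as long as C4' is a ketone or ketal carbon, C1' is not a stereocentre, and the union of the two halves has to control C2 only.

## Retrosynthetic reasoning

**C4'–Br (14 to 13).** The tertiary C4'–Br bond is cut first, together with one C–H bond of the C4' methyl group. This leads to allylic chloride 13 with an exocyclic C4'=CH2 bond. The tertiary bromide is the most fragile function and should be made last. Ionic bromide delivery is avoided: electrophilic Br–Cl addition would put chlorine on C4', and strong protic acid endangers the O1–C2 ether. The forward reaction must therefore be a neutral Markovnikov hydrobromination by hydrogen-atom transfer, with bromine entering anti to the axial C3' chlorine.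

**C3'–Cl (13 to 12).** The C3'–Cl bond is cut with return of the double bond into the ring (C3'=C4'), giving alkene 12. Chlorine then enters as the electrophile at the less substituted alkene carbon, which is the regiochemistry the target needs. The forward ene-type chlorination must attack C3' axially, anti to the equatorial C1' substituent, to set C3' relative to C1'.

**C4'–CH3 and the C1' stereocentre (12 to 11 to 10).** The C4'–CH3 bond is cut to enol triflate 11, and 11 is traced to ketone 10. In 10, ring B has a local mirror plane through C1' and C4', so C1' is not a stereocentre. The forward step must choose between the two α-methylene groups C3' and C5' with a chiral base. C1' is thus set by a reagent, independently of C2, which removes the classical C2/C1' relay problem.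

**Ring A (10 to 8).** The O1–C6 and C5–Br bonds are cut together and the ketone is masked as its ketal, giving tertiary alcohol 8 with a 4-methylpent-3-enyl chain. The forward bromonium-induced 6-endo etherification passes through ketal 9. It is run while ring B has no alkene, so only one double bond can react. It sets C5 relative to C2 through a chair transition state.

**C2–C1' (8 to 2 and 4).** The most hindered bond of the molecule is cut, and the C2–O bond is traced to a C2–B bond. This gives a C8 benzoate 2 and a C8 boronic ester 4 of similar size. The forward reaction is a stereospecific 1,2-metalate rearrangement of boronate complex 6, formed from lithiated 5 and 4, followed by oxidation of 7. It creates the quaternary carbinol carbon C2 in one configuration from a secondary alcohol stereocentre. The cut is made here because C2 is the only stereocentre of 8, and both partners are one step from commercial materials.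

**Fragments (2 to 1, 4 to 3).** Benzoate 2 is the hindered ester of alcohol 1, which supplies C2, its methyl group and C3–C6 with both C6 methyl groups. Boronic ester 4 comes from bromide 3 by borylation. Ring B is achiral at this stage.

## Alternatives that were turned down

**Alternative 1:** the textbook route. Ring B is made by an asymmetric [4+2] cycloaddition of the C5 diene with a C4 enone to give methyl ketone A1. The C2–C3 bond is formed by adding the side-chain Grignard reagent, giving carbinol A2. A2 is then cyclised with a bromonium source and treated with Br–Cl.
- The carbonyl of A1 sits next to a stereocentre whose two ring arms are identical for three bonds. Addition should show no useful facial bias, and the two C2 epimers differ only remotely and are hard to separate.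
- The abundant natural form of this carbinol is the mirror image of A2, so the chiral pool gives the wrong enantiomer.
- The end game needs bromonium chemistry on a substrate with two trisubstituted alkenes.
- Chloride opens the ring bromonium ion at the tertiary carbon, giving the constitutional isomer of the target's ring B.

**Alternative 2:** chiral pool for ring A. The tertiary allylic alcohol A3 already holds C2 with its methyl group, its oxygen and the whole ring A chain in the correct configuration. Bromoetherification would give vinyl oxane A4, and a [4+2] cycloaddition of the vinyl group with the C5 diene would give 12 directly.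
- A vinyl group on a quaternary carbon is an unactivated and hindered dienophile. The forcing thermal conditions needed would endanger the β-bromo ether.
- Neither the para/meta orientation nor the C1' configuration is controlled, because the two vinyl faces differ only by CH3 against CH2 on C2.
- An activating group would have to be added and removed, which costs the steps the chiral pool saves.

**Alternative 3:** chiral pool for ring B. The monoterpene A5 supplies C1' and the complete ring B. Its isopropenyl group would be epoxidised to A6, and opening at the CH2 terminus by a prenyl-metal nucleophile would give A2.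
- C2 would arise from epoxidation of a 1,1-disubstituted alkene whose faces C1' cannot distinguish (the same symmetry problem as in alternative 1).
- That alkene is also less reactive than the ring alkene towards peracids.
- Reagent-controlled epoxidation of such alkenes is unreliable.
- The halogenation problems of alternative 1 remain.

Key step: step 3

## Route

Assumption: alcohol 1 in high enantiomeric purity and bromide 3 are taken as commercially available.

Step 1
Reactants: 1 (2R)-6-methylhept-5-en-2-ol
Product: 2 (2R)-6-methylhept-5-en-2-yl 2,4,6-tri(propan-2-yl)benzoate
Conditions: NaH, THF, 0 °C; 2,4,6-tri(propan-2-yl)benzoyl chloride, THF, 60 °C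
Reagents that add atoms: 2,4,6-tri(propan-2-yl)benzoyl chloride CC(C)c1cc(C(C)C)c(C(Cl)=O)c(C(C)C)c1
Why: O-acylation of the sodium alkoxide by the hindered aroyl chloride; the C–O bond of the carbinol is not touched, so the (R) configuration is retained. The bulky ester is the directing and leaving group for step 3.

Step 2
Reactants: 3 8-bromo-1,4-dioxaspiro[4.5]decane
Product: 4 2-(1,4-dioxaspiro[4.5]decan-8-yl)-5,5-dimethyl-1,3,2-dioxaborinane
Conditions: B2neop2, CuI (cat.), PPh3 (cat.), LiOMe, DMF, 25 °C
Reagents that add atoms: bis(neopentyl glycolato)diboron CC1(C)COB(OC1)B1OCC(C)(C)CO1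
Why: Copper-catalysed borylation of a secondary alkyl bromide with a diboron reagent; the ring is symmetric, so the radical character of the C–Br activation has no stereochemical consequence. The neopentyl glycol ester is chosen because its boron atom is less shielded than that of a pinacol ester.

Step 3
Reactants: 2 (2R)-6-methylhept-5-en-2-yl 2,4,6-tri(propan-2-yl)benzoate; 4 2-(1,4-dioxaspiro[4.5]decan-8-yl)-5,5-dimethyl-1,3,2-dioxaborinane
Product: 8 (2R)-2-(1,4-dioxaspiro[4.5]decan-8-yl)-6-methylhept-5-en-2-ol, via α-lithiated benzoate 5 (not isolated), via lithium boronate complex 6 (not isolated), via tertiary boronic ester 7 (not isolated)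
Conditions: s-BuLi, TMEDA, CPME, −60 °C; then 4, −60 °C → 50 °C; then H2O2, NaOH aq, THF, 0 °C → rt
Reagents that add atoms: hydrogen peroxide OO
Why: s-BuLi/TMEDA removes the α-oxygen proton of 2 under direction by the ester carbonyl (the 2,4,6-triisopropylphenyl group blocks attack at C=O and ortho-metalation), giving the configurationally stable organolithium 5 with retention. 5 adds to boron of 4 with retention to give complex 6; on warming, the ring methine carbon (future C1') migrates from boron to C2 anti-periplanar to the departing aryl carboxylate (stereospecific 1,2-metalate rearrangement, inversion at C2) to give 7, which alkaline H2O2 oxidises with retention to 8. The closest known reaction type is the lithiation–borylation of enantioenriched secondary alkyl 2,4,6-triisopropylbenzoates with neopentyl glycol boronic esters to give tertiary boronic esters and tertiary alcohols. No ring is closed; the step forms the C2–C1' bond between the two halves and, after oxidation, the C2–O bond. C2 is the only new stereocentre and is controlled solely by the configuration of 1: the hydroxyl ends where the ester oxygen was and ring B where the hydrogen was, so (R)-1 gives (R)-8. C1' needs no control because the ketal ring is symmetric. The selectivities needed are α-deprotonation over allylic metalation of the prenyl terminus (secured by ester direction at −60 °C) and migration over dissociation of the congested complex 6 (secured by the unhindered neopentyl glycol ester, the good carboxylate leaving group and the slow warm-up).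

Step 4
Reactants: 8 (2R)-2-(1,4-dioxaspiro[4.5]decan-8-yl)-6-methylhept-5-en-2-ol
Product: 10 4-[(2R,5S)-5-bromo-2,6,6-trimethyloxan-2-yl]cyclohexan-1-one, via bromo oxane ketal 9 (not isolated)
Conditions: NBS, (CF3)2CHOH, 0 °C; then 1 M HCl aq, THF, rt
Reagents that add atoms: N-bromosuccinimide O=C1CCC(=O)N1Br; water O
Why: Bromonium formation on the only alkene is followed by attack of the tertiary hydroxyl at the dimethyl-substituted carbon (6-endo, Markovnikov), a mode favoured by the ionising, weakly nucleophilic solvent. The chair transition state with ring B equatorial and the C2 methyl axial places bromine equatorial at C5 and sets (5S) relative to (2R). Dilute aqueous acid then unmasks the ketone without ionising the ether; the C5 epimer and any oxolane regioisomer should be removable by chromatography at this stage.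

Step 5
Reactants: 10 4-[(2R,5S)-5-bromo-2,6,6-trimethyloxan-2-yl]cyclohexan-1-one
Product: 11 (4R)-4-[(2R,5S)-5-bromo-2,6,6-trimethyloxan-2-yl]cyclohex-1-en-1-yl trifluoromethanesulfonate
Conditions: (S,S)-bis(1-phenylethyl)amine, n-BuLi, LiCl, THF, −78 °C; then PhNTf2, −78 °C → 0 °C
Reagents that add atoms: N-phenylbis(trifluoromethanesulfonimide) O=S(=O)(N(c1ccccc1)S(=O)(=O)C(F)(F)F)C(F)(F)F
Why: Enantioselective deprotonation by a C2-symmetric chiral lithium amide (LiCl mixed aggregate, external quench) removes an axial proton from one of the two α-methylene groups related by the local mirror plane of the 4-substituted cyclohexanone, and O-triflation fixes the result; this step makes C1' stereogenic, (R). The (S,S)-amide is chosen by analogy with the established sense of induction for 4-alkylcyclohexanones. C2 and C5 are too remote to interfere, so the reagent alone decides.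

Step 6
Reactants: 11 (4R)-4-[(2R,5S)-5-bromo-2,6,6-trimethyloxan-2-yl]cyclohex-1-en-1-yl trifluoromethanesulfonate
Product: 12 (2R,5S)-5-bromo-2,6,6-trimethyl-2-[(1R)-4-methylcyclohex-3-en-1-yl]oxane
Conditions: MeZnCl, Pd(PPh3)4 (cat.), THF, 50 °C
Reagents that add atoms: methylzinc chloride C[Zn]Cl
Why: Negishi coupling; zerovalent palladium inserts into the alkenyl C–OTf bond far faster than into the hindered, unactivated secondary C–Br bond. No stereocentre is touched.

Step 7
Reactants: 12 (2R,5S)-5-bromo-2,6,6-trimethyl-2-[(1R)-4-methylcyclohex-3-en-1-yl]oxane
Product: 13 (2R,5S)-5-bromo-2-[(1R,3S)-3-chloro-4-methylidenecyclohexyl]-2,6,6-trimethyloxane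
Conditions: Ca(OCl)2, CO2 (s), CH2Cl2/H2O, 0 °C
Reagents that add atoms: calcium hypochlorite [Ca+2].[O-]Cl.[O-]Cl
Why: Ene-type allylic chlorination by hypochlorous acid generated in the flask: electrophilic chlorine attacks the less substituted alkene carbon C3' along the axial trajectory that leads directly to a chair, on the face anti to the equatorial C1' substituent, and the tertiary C4' cation loses a methyl proton. This should give the axial (3S) chloride, trans to the C1' substituent, with the exocyclic alkene. The di-tertiary ether and the C5 bromide are inert to these near-neutral conditions.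

Step 8
Reactants: 13 (2R,5S)-5-bromo-2-[(1R,3S)-3-chloro-4-methylidenecyclohexyl]-2,6,6-trimethyloxane
Product: 14 (2R,5S)-5-bromo-2-[(1R,3S,4S)-4-bromo-3-chloro-4-methylcyclohexyl]-2,6,6-trimethyloxane
Conditions: Co(acac)2 (cat.), t-BuOOH (cat.), Et3SiH, TsBr, n-PrOH, rt
Reagents that add atoms: 4-methylbenzenesulfonyl bromide Cc1ccc(cc1)S(=O)(=O)Br
Why: Markovnikov hydrobromination by hydrogen-atom transfer: a cobalt hydride delivers H to the terminal CH2, and the tertiary C4' radical abstracts bromine from the sulfonyl bromide. Bromine transfer along the axial direction, anti to the axial C3' chlorine, should give the trans-diaxial bromochloride with equatorial methyl, (4S). The neutral radical conditions avoid ionising the O1–C2 ether and avoid the reversed regiochemistry of ionic Br–Cl addition.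

## Compound list

1 | (2R)-6-methylhept-5-en-2-ol | CC(C)=CCC[C@@H](C)O | starting material
2 | (2R)-6-methylhept-5-en-2-yl 2,4,6-tri(propan-2-yl)benzoate | CC(C)=CCC[C@@H](C)OC(=O)c1c(C(C)C)cc(C(C)C)cc1C(C)C | intermediate
3 | 8-bromo-1,4-dioxaspiro[4.5]decane | BrC1CCC2(CC1)OCCO2 | starting material
4 | 2-(1,4-dioxaspiro[4.5]decan-8-yl)-5,5-dimethyl-1,3,2-dioxaborinane | CC1(C)COB(OC1)C1CCC2(CC1)OCCO2 | intermediate
5 | (2R)-2-lithio-6-methylhept-5-en-2-yl 2,4,6-tri(propan-2-yl)benzoate | CC(C)=CCC[C@@]([Li])(C)OC(=O)c1c(C(C)C)cc(C(C)C)cc1C(C)C | intermediate
6 | lithium (1,4-dioxaspiro[4.5]decan-8-yl)(2,2-dimethylpropane-1,3-diolato)[(2R)-6-methyl-2-{[2,4,6-tri(propan-2-yl)benzoyl]oxy}hept-5-en-2-yl]borate | [Li+].CC(C)=CCC[C@@]([B-]1(OCC(C)(C)CO1)C1CCC2(CC1)OCCO2)(C)OC(=O)c1c(C(C)C)cc(C(C)C)cc1C(C)C | intermediate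
7 | 2-[(2S)-2-(1,4-dioxaspiro[4.5]decan-8-yl)-6-methylhept-5-en-2-yl]-5,5-dimethyl-1,3,2-dioxaborinane | CC(C)=CCC[C@@](C)(B1OCC(C)(C)CO1)C1CCC2(CC1)OCCO2 | intermediate
8 | (2R)-2-(1,4-dioxaspiro[4.5]decan-8-yl)-6-methylhept-5-en-2-ol | CC(C)=CCC[C@@](C)(O)C1CCC2(CC1)OCCO2 | intermediate
9 | 8-[(2R,5S)-5-bromo-2,6,6-trimethyloxan-2-yl]-1,4-dioxaspiro[4.5]decane | CC1(C)O[C@@](C)(C2CCC3(CC2)OCCO3)CC[C@@H]1Br | intermediate
10 | 4-[(2R,5S)-5-bromo-2,6,6-trimethyloxan-2-yl]cyclohexan-1-one | CC1(C)O[C@@](C)(C2CCC(=O)CC2)CC[C@@H]1Br | intermediate
11 | (4R)-4-[(2R,5S)-5-bromo-2,6,6-trimethyloxan-2-yl]cyclohex-1-en-1-yl trifluoromethanesulfonate | CC1(C)O[C@@](C)([C@@H]2CCC(OS(=O)(=O)C(F)(F)F)=CC2)CC[C@@H]1Br | intermediate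
12 | (2R,5S)-5-bromo-2,6,6-trimethyl-2-[(1R)-4-methylcyclohex-3-en-1-yl]oxane | CC1(C)O[C@@](C)([C@@H]2CCC(C)=CC2)CC[C@@H]1Br | intermediate
13 | (2R,5S)-5-bromo-2-[(1R,3S)-3-chloro-4-methylidenecyclohexyl]-2,6,6-trimethyloxane | CC1(C)O[C@@](C)([C@@H]2CCC(=C)[C@@H](Cl)C2)CC[C@@H]1Br | intermediate
14 | (2R,5S)-5-bromo-2-[(1R,3S,4S)-4-bromo-3-chloro-4-methylcyclohexyl]-2,6,6-trimethyloxane (deoxy isocaespitol) | CC1(C)O[C@@](C)([C@@H]2CC[C@](C)(Br)[C@@H](Cl)C2)CC[C@@H]1Br | target

## Step count and least certain steps

Total step count: 8. Longest linear sequence: 7 steps (1 → 2 → 8 → 10 → 11 → 12 → 13 → 14); step 2 is the only step off this line. The stereocentres are set at C2 in step 3, C5 in step 4, C1' in step 5, C3' in step 7 and C4' in step 8.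

**Step 3 (key step).** The likely failure is dissociation of the congested complex 6 back to 5 and 4 before the secondary ring carbon migrates, followed by decomposition of 5; slow complexation at −60 °C would have the same effect. The fallback sets out from 2 and delivers the ring as an sp2 carbon, which is less hindered and migrates more readily.
- The commercial enol triflate 1,4-dioxaspiro[4.5]dec-7-en-8-yl trifluoromethanesulfonate F1 is borylated (B2neop2, PdCl2(dppf), KOAc, dioxane) to the alkenyl boronic ester 2-(1,4-dioxaspiro[4.5]dec-7-en-8-yl)-5,5-dimethyl-1,3,2-dioxaborinane F2.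
- 5, generated from 2 as in step 3, is trapped with F2; migration and oxidation should give the tertiary allylic alcohol (2R)-2-(1,4-dioxaspiro[4.5]dec-7-en-8-yl)-6-methylhept-5-en-2-ol F3.
- Hydroxyl-directed hydrogenation with [Rh(nbd)(dppb)]BF4 and H2 should saturate only the allylic ring alkene, creating no stereocentre. The route is rejoined at 8.

**Step 4.** Two processes compete with the desired closure: attack of the hydroxyl at the secondary carbon of the bromonium ion (5-exo closure to an oxolane), and closure through the chair with ring B axial (C5 epimer). The fallback sets out from 8 and separates ring closure from bromination.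
- Oxymercuration with Hg(OCOCF3)2 in MeNO2 opens the mercurinium ion strongly at the tertiary carbon; anion exchange with KBr should give bromo[(3S,6R)-6-(1,4-dioxaspiro[4.5]decan-8-yl)-2,2,6-trimethyloxan-3-yl]mercury F4.
- Bromodemercuration with retention (Br2, LiBr, pyridine, dark) returns to the route at 9, which is hydrolysed to 10 as in step 4.

**Step 5.** The risk is insufficient discrimination between the two α-methylene groups, or the opposite sense of induction, which would carry the C1' epimer through the rest of the route. The fallback sets out from 10 and uses enamine catalysis instead of a chiral base.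
- α-Chlorination with N-chlorosuccinimide and a C2-symmetric 2,5-diphenylpyrrolidine catalyst, with axial delivery of chlorine, should give (2S,4R)-4-[(2R,5S)-5-bromo-2,6,6-trimethyloxan-2-yl]-2-chlorocyclohexan-1-one F5. This sets C1' and C3' together.
- Wittig methylenation (Ph3P=CH2, THF, −78 °C → 0 °C) rejoins the route at 13, bypassing steps 5 to 7.

**Step 7.** Capture of the β-chloro cation by water (chlorohydrin formation) may compete with proton loss, and attack on the other alkene face would give the C3' epimer. The fallback sets out from 12 and makes the water capture deliberate.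
- N-Chlorosuccinimide in aqueous acetone should give, by Markovnikov and trans-diaxial opening, the chlorohydrin (1S,2S,4R)-4-[(2R,5S)-5-bromo-2,6,6-trimethyloxan-2-yl]-2-chloro-1-methylcyclohexan-1-ol F6.
- Dehydration of the tertiary alcohol (SOCl2, pyridine, 0 °C) returns to the route at 13. An endocyclic alkene isomer formed alongside would converge on the same C4' radical in step 8.

**Step 8.** Bromine transfer syn to the chlorine would give the C4' epimer; loss of a chlorine atom from the β-chloro radical or simple reduction of the radical are the other failure modes. The fallback sets out from 13 and uses the ionic manifold: brief exposure to anhydrous HBr in CH2Cl2 at −78 °C should protonate the exocyclic alkene to the tertiary C4' cation, which is bridged by the axial chlorine and opened by bromide from the opposite face. This arrives directly at 14 and makes no new compound. The low temperature and short contact time are needed to keep the O1–C2 ether from ionising.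

## Further compounds

F1 | step 3 | 1,4-dioxaspiro[4.5]dec-7-en-8-yl trifluoromethanesulfonate | O=S(=O)(OC1=CCC2(CC1)OCCO2)C(F)(F)F
F2 | step 3 | 2-(1,4-dioxaspiro[4.5]dec-7-en-8-yl)-5,5-dimethyl-1,3,2-dioxaborinane | CC1(C)COB(OC1)C1=CCC2(CC1)OCCO2
F3 | step 3 | (2R)-2-(1,4-dioxaspiro[4.5]dec-7-en-8-yl)-6-methylhept-5-en-2-ol | CC(C)=CCC[C@@](C)(O)C1=CCC2(CC1)OCCO2
F4 | step 4 | bromo[(3S,6R)-6-(1,4-dioxaspiro[4.5]decan-8-yl)-2,2,6-trimethyloxan-3-yl]mercury | CC1(C)O[C@@](C)(C2CCC3(CC2)OCCO3)CC[C@@H]1[Hg]Br
F5 | step 5 | (2S,4R)-4-[(2R,5S)-5-bromo-2,6,6-trimethyloxan-2-yl]-2-chlorocyclohexan-1-one | CC1(C)O[C@@](C)([C@@H]2CCC(=O)[C@@H](Cl)C2)CC[C@@H]1Br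
F6 | step 7 | (1S,2S,4R)-4-[(2R,5S)-5-bromo-2,6,6-trimethyloxan-2-yl]-2-chloro-1-methylcyclohexan-1-ol | CC1(C)O[C@@](C)([C@@H]2CC[C@](C)(O)[C@@H](Cl)C2)CC[C@@H]1Br
F0 | step 8 | none | none
A1 | alternative 1 | 1-[(1R)-4-methylcyclohex-3-en-1-yl]ethan-1-one | CC(=O)[C@@H]1CCC(C)=CC1
A2 | alternative 1 | (2R)-6-methyl-2-[(1R)-4-methylcyclohex-3-en-1-yl]hept-5-en-2-ol | CC(C)=CCC[C@@](C)(O)[C@@H]1CCC(C)=CC1
A3 | alternative 2 | (3R)-3,7-dimethylocta-1,6-dien-3-ol | CC(C)=CCC[C@@](C)(O)C=C
A4 | alternative 2 | (2R,5S)-5-bromo-2-ethenyl-2,6,6-trimethyloxane | CC1(C)O[C@@](C)(C=C)CC[C@@H]1Br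
A5 | alternative 3 | (4R)-1-methyl-4-(prop-1-en-2-yl)cyclohex-1-ene | C=C(C)[C@@H]1CCC(C)=CC1
A6 | alternative 3 | (2S)-2-methyl-2-[(1R)-4-methylcyclohex-3-en-1-yl]oxirane | C[C@@]1(CO1)[C@@H]2CCC(C)=CC2
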